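A direct plan would close ring C last. Ring A would be dressed by carbamate-directed metalations, through the C-silylated bis-carbamate A1, into the silylaryl triflate A2. Fluoride would turn A2 into aryne A3, which would insert into the (S)-silyloxy Weinreb amide A4 to give the tris-MOM flavanone A5, and hot aqueous HCl would then free the three phenols. Its weakest steps would be:
(a) the cleavage of one of the two equivalent carbamates of A1, a statistical step inside a six-step run-up that builds neither a ring nor a stereocentre;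
(b) the aryne insertion, which would spend both finished halves on a ring closure without precedent for an aliphatic β-oxido amide, would have to add the alkoxide at the aryne carbon next to the prenyl group, and would risk β-elimination or retro-aldol cleavage of the alkoxide and with it the C2 configuration;
(c) the final triple acetal hydrolysis, which would expose the prenyl alkene to acid and, once the 5-OH is free, ring C to opening to the chalcone (racemisation, 6-/8-prenyl scrambling).

Plan of the new route. The retrosynthesis first cuts the C8–CH2 bond and returns the prenyl group to O5 (retro para-Claisen–Cope), then cuts C2–C1' (retro 1,4-arylation) to a 5-prenyloxychromone and an arylboronic acid, then the two O-alkyl bonds. Rings A and C enter fused as a bought chromone, ring B is joined to C2 afterwards, and the substitution of ring A is completed last. The enabling feature is that C8 is para to O5 across ring A, C6–H is the only open position ortho to O5 (C4a is quaternary), and the C4 carbonyl sits peri to O5 as a binding site for a Lewis acid. A prenyl group on O5 can therefore travel O5 → C6 → C8 by two [3,3] shifts and leave the hydrogen-bonded 5-OH behind; its precursor is an isomer that is reached by O-alkylations and one catalytic C–C coupling. Hence there is no aryne, no pair of equivalent groups to tell apart and no protecting group on ring A (the prenyl group masks O5 until it moves); ring C is never built from an open chain, and the last step is a fluoride desilylation in place of an acid hydrolysis.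

Key step: step 6

Assumption: the (S)-biaryl bisphosphine on rhodium is taken to deliver the aryl group to the Re face of C2 of the chromone (O1 > C3 > H), the topologically equal face to the one attacked in 2-cyclohexenone; if the opposite sense were found, the (R)-ligand would be used.
Abbreviations: (S)-MeO-F12-BIPHEP is (S)-2,2'-bis[bis(3,4,5-trifluorophenyl)phosphino]-6,6'-dimethoxy-1,1'-biphenyl; TBS is tert-butyldimethylsilyl; fod is 6,6,7,7,8,8,8-heptafluoro-2,2-dimethyloctane-3,5-dionate.

Step 1
Reactants: 1 5,7-dihydroxy-4H-chromen-4-one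
Product: 2 5-hydroxy-7-methoxy-4H-chromen-4-one
Conditions: MeI (1.05 equiv), K2CO3 (1.1 equiv), acetone, rt → 40 °C
Reagents that add atoms: iodomethane, CI
Why: Williamson ether synthesis in which the 7-OH, a vinylogous carboxylic acid conjugated with C4=O, is far more acidic than the 5-OH locked in a hydrogen bond to C4=O, so one equivalent of weak base and iodomethane should methylate O7 alone.

Step 2
Reactants: 2 5-hydroxy-7-methoxy-4H-chromen-4-one; 3 prenyl bromide (1-bromo-3-methylbut-2-ene)
Product: 4 7-methoxy-5-(3-methylbut-2-en-1-yloxy)-4H-chromen-4-one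
Conditions: 3 (1.5 equiv), K2CO3 (2 equiv), DMF, 40 °C
Reagents that add atoms: none
Why: Williamson O-alkylation of the remaining hydrogen-bonded phenol by a reactive allylic bromide in a dipolar aprotic solvent, where the potassium phenoxide reacts at oxygen and not at C6 or C8 and anhydrous carbonate leaves the pyrone ring closed.

Step 3
Reactants: 5 4-bromobenzene-1,2-diol
Product: 6 4-bromo-1,2-bis(tert-butyldimethylsilyloxy)benzene
Conditions: TBSCl (2.5 equiv), imidazole (5 equiv), DMF, rt
Reagents that add atoms: tert-butyldimethylsilyl chloride, CC(C)(C)[Si](C)(C)Cl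
Why: imidazole-promoted O-silylation of both phenols, which masks the catechol as ethers that tolerate the organolithium, rhodium and europium reagents and fall to fluoride at the end.

Step 4
Reactants: 6 4-bromo-1,2-bis(tert-butyldimethylsilyloxy)benzene
Product: 9 [3,4-bis(tert-butyldimethylsilyloxy)phenyl]boronic acid, via aryllithium 7 (not isolated), via lithium aryltriisopropoxyborate 8 (not isolated)
Conditions: n-BuLi (1.05 equiv), THF, −78 °C; B(OiPr)3 (1.5 equiv), −78 °C → rt; 1 M aq. HCl to pH 5, 0 °C
Reagents that add atoms: triisopropyl borate, CC(C)OB(OC(C)C)OC(C)C; water, O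
Why: bromine–lithium exchange and trapping of the aryllithium by the borate ester (borylation), then hydrolysis, in which the lithium sits meta and para to the silyloxy groups so that no silyl shift to carbon can occur and the aryl silyl ethers survive the brief, almost neutral work-up.

Step 5
Reactants: 4 7-methoxy-5-(3-methylbut-2-en-1-yloxy)-4H-chromen-4-one; 9 [3,4-bis(tert-butyldimethylsilyloxy)phenyl]boronic acid
Product: 10 (2S)-2-[3,4-bis(tert-butyldimethylsilyloxy)phenyl]-7-methoxy-5-(3-methylbut-2-en-1-yloxy)chroman-4-one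
Conditions: 9 (2.0 equiv), [Rh(OH)((S)-MeO-F12-BIPHEP)]2 (2.5 mol %), CH2Cl2/H2O (10:1), rt
Reagents that add atoms: none
Why: rhodium-catalysed asymmetric 1,4-addition of an arylboronic acid to the C2=C3–C4=O enone of a chromone (Hayashi–Miyaura reaction), in which transmetallation gives an aryl complex of monovalent rhodium, C2=C3 inserts with the aryl group delivered to the Re face of C2 under control of the (S)-biaryl bisphosphine to set (2S), and water protonates the oxa-π-allyl rhodium at C3; the electron-poor ligand lets the reaction run at room temperature without added base, so the product should neither open to the chalcone nor suffer 1,2-addition, and the prenyl ether and silyl ethers are not touched.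

Step 6
Reactants: 10 (2S)-2-[3,4-bis(tert-butyldimethylsilyloxy)phenyl]-7-methoxy-5-(3-methylbut-2-en-1-yloxy)chroman-4-one
Product: 13 (2S)-2-[3,4-bis(tert-butyldimethylsilyloxy)phenyl]-5-hydroxy-7-methoxy-8-(3-methylbut-2-en-1-yl)chroman-4-one, via ortho-dienone 11 (not isolated), via para-dienone 12 (not isolated)
Conditions: Eu(fod)3 (10 mol %), NaHCO3 (solid, 1 equiv), CHCl3 (ethanol-free), 60 °C, sealed tube, Ar
Reagents that add atoms: none
Why: Eu(fod)3 binds the C4 carbonyl and the peri ether oxygen O5 and so lowers the barrier of the aromatic Claisen [3,3] shift of the prenyl group from O5 to C6, the only open ortho carbon, to give ortho-dienone 11 with an inverted (1,1-dimethylallyl) group; a Cope [3,3] shift across C6–C7=C8 then moves the allyl unit to C8, para to O5, with a second inversion that restores the linear prenyl group in para-dienone 12, and tautomerisation gives phenol 13. The closest known reaction type is the europium-catalysed para-Claisen–Cope rearrangement of 5-O-prenylflavonoids to 8-prenylflavonoids. No ring is closed, and the sp3 centres at C6 of 11 and C8 of 12 are lost on aromatisation, so no new stereocentre remains; C2 takes no part, and without base or Brønsted acid ring C should not open. The selectivity needed is C8 over C6, that is, a Cope shift faster than enolisation of 11; the substrate secures it because the tertiary allyl group at C6 is wedged between the C5 carbonyl and the C7 methoxy group, which strains 11 and speeds the second shift, while C8 carries only hydrogen and the other ortho position, C4a, is quaternary. The driving force is rearomatisation and the hydrogen bond of the new 5-OH to C4=O, and the silyl ethers and the trisubstituted alkene are inert to the Lewis acid.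

Step 7
Reactants: 13 (2S)-2-[3,4-bis(tert-butyldimethylsilyloxy)phenyl]-5-hydroxy-7-methoxy-8-(3-methylbut-2-en-1-yl)chroman-4-one
Product: 14 (2S)-2-(3,4-dihydroxyphenyl)-5-hydroxy-7-methoxy-8-(3-methylbut-2-en-1-yl)chroman-4-one
Conditions: Et3N·3HF (6 equiv), THF, 0 °C → rt, Ar; pH 6 buffer work-up
Reagents that add atoms: none
Why: fluoride-mediated cleavage of the two aryl silyl ethers (desilylation) under slightly acidic, non-basic conditions, which should leave ring C closed (no retro-oxa-Michael, so C2 stays S and the prenyl group stays at C8) and does not touch the prenyl alkene.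

**Compound list**

1 | 5,7-dihydroxy-4H-chromen-4-one (5,7-dihydroxychromone) | O=c1ccoc2cc(O)cc(O)c12 | starting material
2 | 5-hydroxy-7-methoxy-4H-chromen-4-one | COc1cc(O)c2c(c1)occc2=O | intermediate
3 | prenyl bromide (1-bromo-3-methylbut-2-ene) | CC(C)=CCBr | starting material
4 | 7-methoxy-5-(3-methylbut-2-en-1-yloxy)-4H-chromen-4-one | COc1cc(OCC=C(C)C)c2c(c1)occc2=O | intermediate
5 | 4-bromobenzene-1,2-diol (4-bromocatechol) | Oc1ccc(Br)cc1O | starting material
6 | 4-bromo-1,2-bis(tert-butyldimethylsilyloxy)benzene | CC(C)(C)[Si](C)(C)Oc1ccc(Br)cc1O[Si](C)(C)C(C)(C)C | intermediate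
7 | [3,4-bis(tert-butyldimethylsilyloxy)phenyl]lithium | [Li]c1ccc(O[Si](C)(C)C(C)(C)C)c(O[Si](C)(C)C(C)(C)C)c1 | intermediate (not isolated)
8 | lithium [3,4-bis(tert-butyldimethylsilyloxy)phenyl]tri(propan-2-yloxy)borate | [Li+].CC(C)O[B-](OC(C)C)(OC(C)C)c1ccc(O[Si](C)(C)C(C)(C)C)c(O[Si](C)(C)C(C)(C)C)c1 | intermediate (not isolated)
9 | [3,4-bis(tert-butyldimethylsilyloxy)phenyl]boronic acid | OB(O)c1ccc(O[Si](C)(C)C(C)(C)C)c(O[Si](C)(C)C(C)(C)C)c1 | intermediate
10 | (2S)-2-[3,4-bis(tert-butyldimethylsilyloxy)phenyl]-7-methoxy-5-(3-methylbut-2-en-1-yloxy)chroman-4-one | COc1cc(OCC=C(C)C)c2c(c1)O[C@H](c1ccc(O[Si](C)(C)C(C)(C)C)c(O[Si](C)(C)C(C)(C)C)c1)CC2=O | intermediate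
11 | (2S)-2-[3,4-bis(tert-butyldimethylsilyloxy)phenyl]-7-methoxy-6-(2-methylbut-3-en-2-yl)-2,3-dihydro-4H-chromene-4,5(6H)-dione, C6 configuration undefined | COC1=CC2=C(C(=O)C1C(C)(C)C=C)C(=O)C[C@@H](c1ccc(O[Si](C)(C)C(C)(C)C)c(O[Si](C)(C)C(C)(C)C)c1)O2 | intermediate (not isolated)
12 | (2S)-2-[3,4-bis(tert-butyldimethylsilyloxy)phenyl]-7-methoxy-8-(3-methylbut-2-en-1-yl)-2,3-dihydro-4H-chromene-4,5(8H)-dione, C8 configuration undefined | COC1=CC(=O)C2=C(C1CC=C(C)C)O[C@H](c1ccc(O[Si](C)(C)C(C)(C)C)c(O[Si](C)(C)C(C)(C)C)c1)CC2=O | intermediate (not isolated)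
13 | (2S)-2-[3,4-bis(tert-butyldimethylsilyloxy)phenyl]-5-hydroxy-7-methoxy-8-(3-methylbut-2-en-1-yl)chroman-4-one | COc1cc(O)c2c(c1CC=C(C)C)O[C@H](c1ccc(O[Si](C)(C)C(C)(C)C)c(O[Si](C)(C)C(C)(C)C)c1)CC2=O | intermediate
14 | (2S)-2-(3,4-dihydroxyphenyl)-5-hydroxy-7-methoxy-8-(3-methylbut-2-en-1-yl)chroman-4-one | COc1cc(O)c2c(c1CC=C(C)C)O[C@H](c1ccc(O)c(O)c1)CC2=O | target

Total step count: 7. Longest linear sequence: 5 steps (steps 1, 2, 5, 6, 7 from 1; the boronic acid branch, steps 3 and 4, joins at step 5).

Steps most likely to fail: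

1. Step 6. The relay may stop after the first shift (enolisation of the ortho-dienone fixes the tertiary allyl group at C6), the Lewis acid may cleave the prenyl ether, or prolonged heating with the Lewis acid may erode the C2 configuration. The fallback moves the relay in front of the stereocentre. It sets out from chromone 4, which is rearranged under the same europium catalysis (or by heating in N,N-diethylaniline, since nothing in 4 can epimerise) to 5-hydroxy-7-methoxy-8-(3-methylbut-2-en-1-yl)-4H-chromen-4-one F1, freed from any C6 isomer at this cheap stage. The hydrogen-bonded 5-OH is silylated (TBSOTf, 2,6-lutidine, CH2Cl2) to 5-(tert-butyldimethylsilyloxy)-7-methoxy-8-(3-methylbut-2-en-1-yl)-4H-chromen-4-one F2. The rhodium-catalysed arylation with 9 under the conditions of step 5 should then give (2S)-2-[3,4-bis(tert-butyldimethylsilyloxy)phenyl]-5-(tert-butyldimethylsilyloxy)-7-methoxy-8-(3-methylbut-2-en-1-yl)chroman-4-one F3. The fluoride treatment of step 7 removes all three silyl groups, so the route is rejoined at 14.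

2. Step 5. Insertion of the electron-rich 5,7-dialkoxychromone may be slow, protodeboronation of 9 may outrun the addition, or the facial selectivity may be poor. In the fallback, 4 and 9 are joined without a chiral ligand ([Rh(OH)(cod)]2, dioxane/H2O, 50 °C) to racemic 2-[3,4-bis(tert-butyldimethylsilyloxy)phenyl]-7-methoxy-5-(3-methylbut-2-en-1-yloxy)chroman-4-one F4. The wrong enantiomer is then removed by kinetic resolution through Noyori–Ikariya asymmetric transfer hydrogenation (RuCl[(R,R)-TsDPEN](p-cymene), HCO2H/Et3N). This is expected to reduce the (2R)-ketone to (2R,4R)-2-[3,4-bis(tert-butyldimethylsilyloxy)phenyl]-7-methoxy-5-(3-methylbut-2-en-1-yloxy)chroman-4-ol F5 and to leave the (2S)-ketone, which is 10, where the route is rejoined.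

3. Step 2. Alkylation of the hydrogen-bonded 5-OH may be incomplete, C-alkylation at C6 or C8 may compete, or the base may open the pyrone ring. The fallback puts the prenyl group on oxygen before ring C exists. It sets out from prenyl bromide 3 and commercial 1-(2,6-dihydroxy-4-methoxyphenyl)ethan-1-one F6, used in place of 1 and 2. Mono-O-alkylation (K2CO3, acetone; the second hydroxyl stays hydrogen-bonded to the acetyl group) gives 1-[2-hydroxy-4-methoxy-6-(3-methylbut-2-en-1-yloxy)phenyl]ethan-1-one F7. Condensation with N,N-dimethylformamide dimethyl acetal gives (E)-3-(dimethylamino)-1-[2-hydroxy-4-methoxy-6-(3-methylbut-2-en-1-yloxy)phenyl]prop-2-en-1-one F8, and warming in acetic acid closes the pyrone ring with loss of dimethylamine to give chromone 4.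

**Further compounds**

F1 | step 6 | 5-hydroxy-7-methoxy-8-(3-methylbut-2-en-1-yl)-4H-chromen-4-one | COc1cc(O)c2c(c1CC=C(C)C)occc2=O
F2 | step 6 | 5-(tert-butyldimethylsilyloxy)-7-methoxy-8-(3-methylbut-2-en-1-yl)-4H-chromen-4-one | COc1cc(O[Si](C)(C)C(C)(C)C)c2c(c1CC=C(C)C)occc2=O
F3 | step 6 | (2S)-2-[3,4-bis(tert-butyldimethylsilyloxy)phenyl]-5-(tert-butyldimethylsilyloxy)-7-methoxy-8-(3-methylbut-2-en-1-yl)chroman-4-one | COc1cc(O[Si](C)(C)C(C)(C)C)c2c(c1CC=C(C)C)O[C@H](c1ccc(O[Si](C)(C)C(C)(C)C)c(O[Si](C)(C)C(C)(C)C)c1)CC2=O
F4 | step 5 | racemic 2-[3,4-bis(tert-butyldimethylsilyloxy)phenyl]-7-methoxy-5-(3-methylbut-2-en-1-yloxy)chroman-4-one | COc1cc(OCC=C(C)C)c2c(c1)OC(c1ccc(O[Si](C)(C)C(C)(C)C)c(O[Si](C)(C)C(C)(C)C)c1)CC2=O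
F5 | step 5 | (2R,4R)-2-[3,4-bis(tert-butyldimethylsilyloxy)phenyl]-7-methoxy-5-(3-methylbut-2-en-1-yloxy)chroman-4-ol | COc1cc(OCC=C(C)C)c2c(c1)O[C@@H](c1ccc(O[Si](C)(C)C(C)(C)C)c(O[Si](C)(C)C(C)(C)C)c1)C[C@H]2O
F6 | step 2 | 1-(2,6-dihydroxy-4-methoxyphenyl)ethan-1-one | COc1cc(O)c(C(C)=O)c(O)c1
F7 | step 2 | 1-[2-hydroxy-4-methoxy-6-(3-methylbut-2-en-1-yloxy)phenyl]ethan-1-one | COc1cc(O)c(C(C)=O)c(OCC=C(C)C)c1
F8 | step 2 | (E)-3-(dimethylamino)-1-[2-hydroxy-4-methoxy-6-(3-methylbut-2-en-1-yloxy)phenyl]prop-2-en-1-one | COc1cc(O)c(C(=O)/C=C/N(C)C)c(OCC=C(C)C)c1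
A1 | direct plan | 5-methoxy-2-(trimethylsilyl)-1,3-phenylene bis(N-isopropylcarbamate) | COc1cc(OC(=O)NC(C)C)c([Si](C)(C)C)c(OC(=O)NC(C)C)c1
A2 | direct plan | 3-methoxy-5-(methoxymethoxy)-2-(3-methylbut-2-en-1-yl)-6-(trimethylsilyl)phenyl trifluoromethanesulfonate | COc1cc(OCOC)c([Si](C)(C)C)c(OS(=O)(=O)C(F)(F)F)c1CC=C(C)C
A3 | direct plan | 5-methoxy-3-(methoxymethoxy)-6-(3-methylbut-2-en-1-yl)-1,2-didehydrobenzene | CC(C)=CCC1=C(OC)C=C(OCOC)C#C1
A4 | direct plan | (S)-3-[3,4-bis(methoxymethoxy)phenyl]-N-methoxy-N-methyl-3-(trimethylsilyloxy)propanamide | C[Si](C)(C)O[C@H](c1ccc(OCOC)c(OCOC)c1)CC(=O)N(C)OC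
A5 | direct plan | (2S)-2-[3,4-bis(methoxymethoxy)phenyl]-7-methoxy-5-(methoxymethoxy)-8-(3-methylbut-2-en-1-yl)chroman-4-one | COc1cc(OCOC)c2c(c1CC=C(C)C)O[C@H](c1ccc(OCOC)c(OCOC)c1)CC2=O
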